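**Plan**
1. The last cut is the biaryl bond between ring C (on the oxolane) and ring D (on the tetralin). It gives a chloroarene tetralin and an arylboronate oxolane, each built on a simple guaiacol.
2. Tetralin half: C4 is a benzylic CH2 bonded to the tertiary carbinol C3, so the C4–C4a bond is cut to a ring-A aryl anion and a 2,2-disubstituted oxirane spanning C3/C4, opened at its CH2 end.
3. Before that, the oxirane comes from a 2-substituted allylic alcohol (C3 grown from an acyl carbon), C2–CH2O from an enolate alkoxymethylation, and C1–ring D from a cuprate addition to a ring-A cinnamoyl imide.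
4. Oxolane half: cuts at C4–CH2Ar (aryl cuprate on a spiro-oxirane), O1–C5 (Williamson closure to a 4-methylene oxolane) and C2–C3 (syn-aldol).
5. Forward: open chain, then ring B by the anionic closure; separately aldol, oxolane ring, spiro-oxirane, arylmethyl group, boronate; then biaryl coupling and removal of all benzyl ethers.
6. Stereochemistry: tetralin C1/C2 and oxolane C2/C3 from (R)-4-benzyl-oxazolidin-2-one; tetralin C3 from L-(+)-diethyl tartrate; oxolane C4 from epoxidation anti to the cis C2/C3 substituents.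

Key step: step 14

Assumption: the SMILES is taken as written, i.e. (1S,2S,3S) in the tetralin and (2R,3R,4S) in the oxolane. This places aryl, CH2OH and arylmethyl on one face of the oxolane (2,3-cis), and the route is built for that isomer.

Numbering: tetralin C1 (diarylmethine), C2, C3 (carbinol), C4 (benzylic CH2), C4a/C8a; oxolane O1, C2 (aryl), C3, C4 (carbinol), C5.

Abbreviations: ArA = 5-(benzyloxy)-2-bromo-4-methoxyphenyl; ArD = 4-(benzyloxy)-3-chloro-5-methoxyphenyl; ArC = 4-(benzyloxy)-3-bromo-5-methoxyphenyl; ArE = 4-(benzyloxy)-3-methoxyphenyl.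

**Tetralin half**

Step 1
Reactants: 1 4-bromo-2-methoxyphenol
Product: 2 4-bromo-2-chloro-6-methoxyphenol
Conditions: SO2Cl2, i-Bu2NH (cat.), toluene, 70 °C
Reagents that add atoms: sulfuryl chloride (O=S(=O)(Cl)Cl)
Why: Amine-catalysed electrophilic aromatic chlorination goes ortho to the phenol, and with the para position blocked by bromine only C6 is open.

Step 2
Reactants: 2 4-bromo-2-chloro-6-methoxyphenol
Product: 3 2-(benzyloxy)-5-bromo-1-chloro-3-methoxybenzene
Conditions: BnBr, K2CO3, DMF, 60 °C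
Reagents that add atoms: benzyl bromide (BrCc1ccccc1)
Why: Williamson etherification masks the phenol in a form that tolerates organomagnesium and organolithium reagents.

Step 3
Reactants: 4 2-bromo-5-hydroxy-4-methoxybenzaldehyde
Product: 5 5-(benzyloxy)-2-bromo-4-methoxybenzaldehyde
Conditions: BnBr, K2CO3, DMF, rt
Reagents that add atoms: benzyl bromide (BrCc1ccccc1)
Why: Williamson etherification of the phenoxide should proceed without touching the aldehyde or the aryl bromide.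

Step 4
Reactants: 5 5-(benzyloxy)-2-bromo-4-methoxybenzaldehyde
Product: 6 (E)-3-ArA-prop-2-enoic acid
Conditions: malonic acid, pyridine, piperidine (cat.), 95 °C
Reagents that add atoms: malonic acid (OC(=O)CC(O)=O)
Why: Knoevenagel–Doebner condensation with decarboxylation should give the E-cinnamic acid directly.

Step 5
Reactants: 6 (E)-3-ArA-prop-2-enoic acid; 7 (R)-4-benzyl-1,3-oxazolidin-2-one
Product: 9 (R)-4-benzyl-3-[(E)-3-ArA-prop-2-enoyl]-1,3-oxazolidin-2-one, via mixed pivalic anhydride 8 (not isolated)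
Conditions: PivCl, Et3N, THF, −20 °C; then 7, LiCl, −20 °C → rt
Reagents that add atoms: none
Why: N-acylation of the oxazolidinone through the mixed anhydride with LiCl activation needs no strong base, so the aryl bromide is safe.

Step 6
Reactants: 9 (R)-4-benzyl-3-[(E)-3-ArA-prop-2-enoyl]-1,3-oxazolidin-2-one; 3 2-(benzyloxy)-5-bromo-1-chloro-3-methoxybenzene
Product: 11 (R)-4-benzyl-3-[(3S)-3-ArA-3-ArD-propanoyl]-1,3-oxazolidin-2-one, via arylmagnesium bromide 10 (not isolated)
Conditions: 3, Mg, THF, 45 °C; CuBr·SMe2 (0.5 equiv), THF/Me2S, −40 °C; then 9, −40 → −15 °C; aq. NH4Cl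
Reagents that add atoms: none
Why: Copper-mediated conjugate addition to the magnesium-chelated syn-s-cis enoyl imide should deliver the aryl group to the β-face remote from the 4-benzyl group, setting C1 as S; Mg inserts into C–Br only and the ring-A bromide is inert to the arylcopper species at low temperature.

Step 7
Reactants: 11 (R)-4-benzyl-3-[(3S)-3-ArA-3-ArD-propanoyl]-1,3-oxazolidin-2-one
Product: 13 (R)-4-benzyl-3-[(2S,3S)-2-[(benzyloxy)methyl]-3-ArA-3-ArD-propanoyl]-1,3-oxazolidin-2-one, via trichlorotitanium Z-enolate 12 (not isolated)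
Conditions: TiCl4, i-Pr2NEt, CH2Cl2, 0 °C; then BnOCH2Cl, 0 °C
Reagents that add atoms: benzyl chloromethyl ether (ClCOCc1ccccc1)
Why: Evans alkylation of the chelated Z-titanium enolate with the oxocarbenium-type electrophile should occur anti to the auxiliary benzyl group, setting C2 as S (trans to the C1 aryl in the later ring).

Step 8
Reactants: 13 (R)-4-benzyl-3-[(2S,3S)-2-[(benzyloxy)methyl]-3-ArA-3-ArD-propanoyl]-1,3-oxazolidin-2-one
Product: 15 (2S,3S)-2-[(benzyloxy)methyl]-3-ArA-3-ArD-propanoic acid, via peroxy acid 14 (not isolated)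
Conditions: LiOH, H2O2, THF/H2O, 0 °C; Na2SO3; aq. HCl to pH 3
Reagents that add atoms: hydrogen peroxide (OO)
Why: Hydroperoxide attacks the exocyclic carbonyl of hindered imides selectively (auxiliary hydrolysis), and its low basicity avoids epimerisation at C2 or β-elimination of the benzyloxy group.

Step 9
Reactants: 15 (2S,3S)-2-[(benzyloxy)methyl]-3-ArA-3-ArD-propanoic acid
Product: 16 methyl (2S,3S)-2-[(benzyloxy)methyl]-3-ArA-3-ArD-propanoate
Conditions: MeI, K2CO3, DMF, rt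
Reagents that add atoms: iodomethane (CI)
Why: Carboxylate O-alkylation (SN2 esterification) provides the ester needed for the double organometallic addition.

Step 10
Reactants: 16 methyl (2S,3S)-2-[(benzyloxy)methyl]-3-ArA-3-ArD-propanoate
Product: 18 [(3R,4S)-3-[(benzyloxy)methyl]-4-ArA-4-ArD-2-methylidenebutyl]trimethylsilane, via bis(silylmethyl) carbinol 17 (not isolated)
Conditions: TMSCH2MgCl, CeCl3, THF, −78 °C → rt; aq. NH4Cl; then SiO2, CH2Cl2, rt
Reagents that add atoms: (trimethylsilyl)methylmagnesium chloride (C[Si](C)(C)C[Mg]Cl)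
Why: The weakly basic cerium-modified Grignard reagent should add twice to the ester without enolisation, and Peterson elimination of one β-silyl group on silica turns the acyl carbon into C3 of a 2-substituted allylsilane.

Step 11
Reactants: 18 [(3R,4S)-3-[(benzyloxy)methyl]-4-ArA-4-ArD-2-methylidenebutyl]trimethylsilane
Product: 20 (3R,4S)-3-[(benzyloxy)methyl]-4-ArA-4-ArD-2-methylidenebutan-1-ol, via epoxysilane 19 (not isolated)
Conditions: mCPBA, CH2Cl2/aq. NaHCO3, 0 °C; then Bu4NF, THF, rt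
Reagents that add atoms: 3-chloroperoxybenzoic acid (OOC(=O)c1cccc(Cl)c1)
Why: Prilezhaev epoxidation of the electron-rich allylsilane followed by fluoride-induced β-elimination of the silyl oxirane should give the transposed 2-substituted allylic alcohol; the transient oxirane centre is destroyed, so its configuration is irrelevant.

Step 12
Reactants: 20 (3R,4S)-3-[(benzyloxy)methyl]-4-ArA-4-ArD-2-methylidenebutan-1-ol
Product: 21 {(2S)-2-[(2S,3S)-1-(benzyloxy)-3-ArA-3-ArD-propan-2-yl]oxiran-2-yl}methanol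
Conditions: Ti(OiPr)4 (10 mol%), L-(+)-diethyl tartrate (12 mol%), t-BuOOH, 4 Å MS, CH2Cl2, −20 °C
Reagents that add atoms: tert-butyl hydroperoxide (CC(C)(C)OO)
Why: Sharpless asymmetric epoxidation of the 1,1-disubstituted allylic alcohol is reagent-controlled, and the L-(+)-tartrate should give the (S)-oxirane, which maps onto the S carbinol at C3.

Step 13
Reactants: 21 {(2S)-2-[(2S,3S)-1-(benzyloxy)-3-ArA-3-ArD-propan-2-yl]oxiran-2-yl}methanol
Product: 22 (2R)-2-[(benzyloxy)methyl]-2-[(2S,3S)-1-(benzyloxy)-3-ArA-3-ArD-propan-2-yl]oxirane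
Conditions: NaH, BnBr, Bu4NI (cat.), THF, 0 °C → rt
Reagents that add atoms: benzyl bromide (BrCc1ccccc1)
Why: Williamson benzylation of the primary alkoxide leaves the oxirane intact; a Payne shift of this 2,2-disubstituted epoxy alkoxide is degenerate and returns the same stereoisomer, and the change of descriptor to R is only a change of CIP priority.

Step 14
Reactants: 22 (2R)-2-[(benzyloxy)methyl]-2-[(2S,3S)-1-(benzyloxy)-3-ArA-3-ArD-propan-2-yl]oxirane
Product: 24 (1S,2S,3S)-7-(benzyloxy)-2,3-bis[(benzyloxy)methyl]-1-ArD-6-methoxy-1,2,3,4-tetrahydronaphthalen-3-ol, via aryllithium 23 (not isolated)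
Conditions: t-BuLi (2.1 equiv), THF, −78 °C; then −78 → −20 °C; aq. NH4Cl
Reagents that add atoms: none
Why: tert-Butyllithium exchanges the ring-A bromide within minutes at −78 °C, and the aryllithium 23 then attacks the unsubstituted CH2 terminus of the tethered oxirane in an SN2 fashion, forming C4–C4a and releasing the tertiary lithium alkoxide at C3. The closest known reaction type is the Parham cyclization of an aryllithium onto a tethered epoxide. Ring B closes in the 6-endo-tet mode; the only alternative, a 5-exo attack, would have to occur at the fully substituted oxirane carbon and should not compete. No stereocentre is created: C1 and C2 are untouched and the C3–O bond is never broken, so the configuration set by the Sharpless epoxidation reappears unchanged in the carbinol. The step needs regioselective opening at CH2 and halogen–metal exchange at bromine only; the quaternary oxirane carbon secures the first, and the inertness of the ring-D chloride and the benzyl ethers towards two equivalents of t-BuLi at −78 °C secures the second. Because the ring is closed under basic conditions, no benzylic cation can scramble the diarylmethine centre.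

**Oxolane half**

Step 15
Reactants: 1 4-bromo-2-methoxyphenol
Product: 25 1-(benzyloxy)-4-bromo-2-methoxybenzene
Conditions: BnBr, K2CO3, DMF, rt
Reagents that add atoms: benzyl bromide (BrCc1ccccc1)
Why: Williamson etherification gives the protected ring-E bromide for later Grignard formation.

Step 16
Reactants: 26 3-(benzyloxy)propanoic acid; 7 (R)-4-benzyl-1,3-oxazolidin-2-one
Product: 28 (R)-4-benzyl-3-[3-(benzyloxy)propanoyl]-1,3-oxazolidin-2-one, via mixed pivalic anhydride 27 (not isolated)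
Conditions: PivCl, Et3N, THF, −20 °C; then 7, LiCl, −20 °C → rt
Reagents that add atoms: none
Why: N-acylation through the mixed anhydride gives the aldol donor whose acyl carbon will become oxolane C4 and whose benzyloxymethyl group will sit on C3.

Step 17
Reactants: 29 3-bromo-4-hydroxy-5-methoxybenzaldehyde
Product: 30 4-(benzyloxy)-3-bromo-5-methoxybenzaldehyde
Conditions: BnBr, K2CO3, DMF, 60 °C
Reagents that add atoms: benzyl bromide (BrCc1ccccc1)
Why: Williamson etherification protects the phenol of ring C while the bromide is kept as the later coupling handle.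

Step 18
Reactants: 28 (R)-4-benzyl-3-[3-(benzyloxy)propanoyl]-1,3-oxazolidin-2-one; 30 4-(benzyloxy)-3-bromo-5-methoxybenzaldehyde
Product: 32 (R)-4-benzyl-3-[(2R,3R)-2-[(benzyloxy)methyl]-3-ArC-3-hydroxypropanoyl]-1,3-oxazolidin-2-one, via dibutylboron Z-enolate 31 (not isolated)
Conditions: Bu2BOTf, i-Pr2NEt, CH2Cl2, −78 → 0 °C; then 30, −78 → 0 °C; pH 7 buffer, MeOH, H2O2, 0 °C
Reagents that add atoms: none
Why: The Evans syn-aldol reaction of the Z-boron enolate through a closed chair transition state should set both centres (2R,3R) under auxiliary control, which places aryl and CH2OBn cis on the later oxolane.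

Step 19
Reactants: 32 (R)-4-benzyl-3-[(2R,3R)-2-[(benzyloxy)methyl]-3-ArC-3-hydroxypropanoyl]-1,3-oxazolidin-2-one
Product: 33 (R)-4-benzyl-3-[(2R,3R)-2-[(benzyloxy)methyl]-3-ArC-3-[(tert-butyldimethylsilyl)oxy]propanoyl]-1,3-oxazolidin-2-one
Conditions: TBSOTf, 2,6-lutidine, CH2Cl2, −78 → 0 °C
Reagents that add atoms: tert-butyldimethylsilyl trifluoromethanesulfonate (CC(C)(C)[Si](C)(C)OS(=O)(=O)C(F)(F)F)
Why: O-silylation blocks retro-aldol cleavage and benzylic ionisation during the organometallic and acidic operations that follow.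

Step 20
Reactants: 33 (R)-4-benzyl-3-[(2R,3R)-2-[(benzyloxy)methyl]-3-ArC-3-[(tert-butyldimethylsilyl)oxy]propanoyl]-1,3-oxazolidin-2-one
Product: 35 (2R,3R)-2-[(benzyloxy)methyl]-3-ArC-3-[(tert-butyldimethylsilyl)oxy]propanoic acid, via peroxy acid 34 (not isolated)
Conditions: LiOH, H2O2, THF/H2O, 0 °C → rt; Na2SO3; aq. HCl to pH 3, 0 °C
Reagents that add atoms: hydrogen peroxide (OO)
Why: Hydroperoxide-mediated auxiliary hydrolysis cleaves the exocyclic acyl group of the hindered imide without epimerisation.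

Step 21
Reactants: 35 (2R,3R)-2-[(benzyloxy)methyl]-3-ArC-3-[(tert-butyldimethylsilyl)oxy]propanoic acid
Product: 36 methyl (2R,3R)-2-[(benzyloxy)methyl]-3-ArC-3-[(tert-butyldimethylsilyl)oxy]propanoate
Conditions: MeI, K2CO3, DMF, rt
Reagents that add atoms: iodomethane (CI)
Why: Carboxylate O-alkylation gives the ester for the allylsilane synthesis.

Step 22
Reactants: 36 methyl (2R,3R)-2-[(benzyloxy)methyl]-3-ArC-3-[(tert-butyldimethylsilyl)oxy]propanoate
Product: 38 [(3R,4R)-4-ArC-3-[(benzyloxy)methyl]-4-[(tert-butyldimethylsilyl)oxy]-2-methylidenebutyl]trimethylsilane, via bis(silylmethyl) carbinol 37 (not isolated)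
Conditions: TMSCH2MgCl, CeCl3, THF, −78 °C → rt; aq. NH4Cl; then SiO2, CH2Cl2, rt
Reagents that add atoms: (trimethylsilyl)methylmagnesium chloride (C[Si](C)(C)C[Mg]Cl)
Why: Cerium-mediated double addition and Peterson elimination convert the ester carbon into the future C4 with its exocyclic methylene, as in step 10.

Step 23
Reactants: 38 [(3R,4R)-4-ArC-3-[(benzyloxy)methyl]-4-[(tert-butyldimethylsilyl)oxy]-2-methylidenebutyl]trimethylsilane
Product: 40 (1R,2R)-1-ArC-2-[(benzyloxy)methyl]-3-methylidenebutane-1,4-diol, via epoxysilane 39 (not isolated)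
Conditions: mCPBA, CH2Cl2/aq. NaHCO3, 0 °C; then Bu4NF (3 equiv), THF, rt
Reagents that add atoms: 3-chloroperoxybenzoic acid (OOC(=O)c1cccc(Cl)c1)
Why: Prilezhaev epoxidation and fluoride-induced β-elimination of the silyl oxirane give the allylic alcohol, and the same fluoride removes the silyl ether, exposing the 1,4-diol.

Step 24
Reactants: 40 (1R,2R)-1-ArC-2-[(benzyloxy)methyl]-3-methylidenebutane-1,4-diol
Product: 42 (2R,3R)-2-ArC-3-[(benzyloxy)methyl]-4-methylideneoxolane, via allylic tosylate 41 (not isolated)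
Conditions: TsCl, Et3N, DMAP (cat.), CH2Cl2, 0 °C; then NaH, THF, 0 °C → rt
Reagents that add atoms: none
Why: The primary allylic hydroxyl is sulfonylated selectively and the benzylic alkoxide closes the oxolane by intramolecular Williamson etherification (5-exo-tet), so the C2–O bond is retained and the 2,3-cis relationship from the aldol is carried into the ring.

Step 25
Reactants: 42 (2R,3R)-2-ArC-3-[(benzyloxy)methyl]-4-methylideneoxolane
Product: 43 (3R,6R,7R)-6-ArC-7-[(benzyloxy)methyl]-1,5-dioxaspiro[2.4]heptane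
Conditions: mCPBA, CH2Cl2/aq. NaHCO3, 0 °C
Reagents that add atoms: 3-chloroperoxybenzoic acid (OOC(=O)c1cccc(Cl)c1)
Why: Prilezhaev epoxidation of the exocyclic alkene should occur from the ring face opposite the cis aryl and CH2OBn groups, placing the oxirane oxygen (the future C4 hydroxyl) trans to both.

Step 26
Reactants: 43 (3R,6R,7R)-6-ArC-7-[(benzyloxy)methyl]-1,5-dioxaspiro[2.4]heptane; 25 1-(benzyloxy)-4-bromo-2-methoxybenzene
Product: 45 (2R,3R,4S)-2-ArC-3-[(benzyloxy)methyl]-4-(ArE-methyl)oxolan-4-ol, via arylmagnesium bromide 44 (not isolated)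
Conditions: 25, Mg, THF, 50 °C; then CuI (10 mol%), 43, THF, −30 → 0 °C; aq. NH4Cl
Reagents that add atoms: none
Why: Copper-catalysed SN2 opening of the spiro-oxirane by the aryl Grignard reagent can only occur at the CH2 carbon, so the C4–O bond and the C4 configuration are retained and the arylmethyl group ends up cis to the C2 and C3 substituents.

Step 27
Reactants: 45 (2R,3R,4S)-2-ArC-3-[(benzyloxy)methyl]-4-(ArE-methyl)oxolan-4-ol
Product: 46 (2R,3R,4S)-2-[4-(benzyloxy)-3-methoxy-5-(4,4,5,5-tetramethyl-1,3,2-dioxaborolan-2-yl)phenyl]-3-[(benzyloxy)methyl]-4-(ArE-methyl)oxolan-4-ol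
Conditions: B2pin2, Pd(dppf)Cl2 (5 mol%), KOAc, 1,4-dioxane, 90 °C
Reagents that add atoms: bis(pinacolato)diboron (CC1(C)OB(OC1(C)C)B1OC(C)(C)C(C)(C)O1)
Why: Miyaura borylation converts the aryl bromide into the pinacol boronate and tolerates the free tertiary alcohol and the benzyl ethers.

**Union and deprotection**

Step 28
Reactants: 24 (1S,2S,3S)-7-(benzyloxy)-2,3-bis[(benzyloxy)methyl]-1-ArD-6-methoxy-1,2,3,4-tetrahydronaphthalen-3-ol; 46 pinacol boronate of the oxolane half
Product: 47 hepta-O-benzyl ether of the target (four phenols and three primary alcohols benzylated, both tertiary alcohols free)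
Conditions: Pd(OAc)2 (5 mol%), SPhos (10 mol%), K3PO4, toluene/H2O, 100 °C
Reagents that add atoms: none
Why: Suzuki–Miyaura coupling with an electron-rich dialkylbiarylphosphine should allow oxidative addition into the electron-rich, ortho-alkoxy aryl chloride and form the doubly ortho-oxygenated biaryl without touching any stereocentre.

Step 29
Reactants: 47 hepta-O-benzyl ether of the target
Product: 48 target, (2S,3S,4S)-4-{4-hydroxy-3-[2-hydroxy-5-[(2R,3R,4S)-4-hydroxy-4-(4-hydroxy-3-methoxybenzyl)-3-(hydroxymethyl)oxolan-2-yl]-3-methoxyphenyl]-5-methoxyphenyl}-2,3-bis(hydroxymethyl)-7-methoxy-1,2,3,4-tetrahydronaphthalene-2,6-diol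
Conditions: H2 (1 atm), Pd/C (10 wt%), EtOAc/MeOH, rt
Reagents that add atoms: none
Why: Catalytic hydrogenolysis should remove the four aryl and three primary alkyl benzyl ethers, whereas the hindered secondary C2–O bond of the oxolane is expected to react much more slowly under neutral conditions at atmospheric pressure.

**Compound list**
1 | 4-bromo-2-methoxyphenol | COc1cc(Br)ccc1O | starting material
2 | 4-bromo-2-chloro-6-methoxyphenol | COc1cc(Br)cc(Cl)c1O | intermediate
3 | 2-(benzyloxy)-5-bromo-1-chloro-3-methoxybenzene | COc1cc(Br)cc(Cl)c1OCc1ccccc1 | intermediate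
4 | 2-bromo-5-hydroxy-4-methoxybenzaldehyde | COc1cc(Br)c(C=O)cc1O | starting material
5 | 5-(benzyloxy)-2-bromo-4-methoxybenzaldehyde | COc1cc(Br)c(C=O)cc1OCc1ccccc1 | intermediate
6 | (E)-3-ArA-prop-2-enoic acid | COc1cc(Br)c(/C=C/C(O)=O)cc1OCc1ccccc1 | intermediate
7 | (R)-4-benzyl-1,3-oxazolidin-2-one | O=C1OC[C@@H](Cc2ccccc2)N1 | starting material
8 | (E)-3-ArA-prop-2-enoic pivalic anhydride | COc1cc(Br)c(/C=C/C(=O)OC(=O)C(C)(C)C)cc1OCc1ccccc1 | intermediate
9 | (R)-4-benzyl-3-[(E)-3-ArA-prop-2-enoyl]-1,3-oxazolidin-2-one | COc1cc(Br)c(/C=C/C(=O)N2[C@H](Cc3ccccc3)COC2=O)cc1OCc1ccccc1 | intermediate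
10 | [4-(benzyloxy)-3-chloro-5-methoxyphenyl]magnesium bromide | COc1cc([Mg]Br)cc(Cl)c1OCc1ccccc1 | intermediate
11 | (R)-4-benzyl-3-[(3S)-3-ArA-3-ArD-propanoyl]-1,3-oxazolidin-2-one | COc1cc(cc(Cl)c1OCc1ccccc1)[C@@H](c1cc(OCc2ccccc2)c(OC)cc1Br)CC(=O)N1[C@H](Cc2ccccc2)COC1=O | intermediate
12 | trichlorotitanium (Z)-enolate of 11 | COc1cc(cc(Cl)c1OCc1ccccc1)[C@@H](c1cc(OCc2ccccc2)c(OC)cc1Br)/C=C(\O[Ti](Cl)(Cl)Cl)N1[C@H](Cc2ccccc2)COC1=O | intermediate
13 | (R)-4-benzyl-3-[(2S,3S)-2-[(benzyloxy)methyl]-3-ArA-3-ArD-propanoyl]-1,3-oxazolidin-2-one | COc1cc(cc(Cl)c1OCc1ccccc1)[C@@H](c1cc(OCc2ccccc2)c(OC)cc1Br)[C@@H](COCc1ccccc1)C(=O)N1[C@H](Cc2ccccc2)COC1=O | intermediate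
14 | (2S,3S)-2-[(benzyloxy)methyl]-3-ArA-3-ArD-propaneperoxoic acid | COc1cc(cc(Cl)c1OCc1ccccc1)[C@@H](c1cc(OCc2ccccc2)c(OC)cc1Br)[C@@H](COCc1ccccc1)C(=O)OO | intermediate
15 | (2S,3S)-2-[(benzyloxy)methyl]-3-ArA-3-ArD-propanoic acid | COc1cc(cc(Cl)c1OCc1ccccc1)[C@@H](c1cc(OCc2ccccc2)c(OC)cc1Br)[C@@H](COCc1ccccc1)C(O)=O | intermediate
16 | methyl (2S,3S)-2-[(benzyloxy)methyl]-3-ArA-3-ArD-propanoate | COc1cc(cc(Cl)c1OCc1ccccc1)[C@@H](c1cc(OCc2ccccc2)c(OC)cc1Br)[C@@H](COCc1ccccc1)C(=O)OC | intermediate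
17 | (3S,4S)-3-[(benzyloxy)methyl]-4-ArA-4-ArD-1-(trimethylsilyl)-2-[(trimethylsilyl)methyl]butan-2-ol | COc1cc(cc(Cl)c1OCc1ccccc1)[C@@H](c1cc(OCc2ccccc2)c(OC)cc1Br)[C@@H](COCc1ccccc1)C(O)(C[Si](C)(C)C)C[Si](C)(C)C | intermediate
18 | [(3R,4S)-3-[(benzyloxy)methyl]-4-ArA-4-ArD-2-methylidenebutyl]trimethylsilane | COc1cc(cc(Cl)c1OCc1ccccc1)[C@@H](c1cc(OCc2ccccc2)c(OC)cc1Br)[C@@H](COCc1ccccc1)C(=C)C[Si](C)(C)C | intermediate
19 | trimethyl({2-[(2S,3S)-1-(benzyloxy)-3-ArA-3-ArD-propan-2-yl]oxiran-2-yl}methyl)silane, both epimers at the oxirane carbon | COc1cc(cc(Cl)c1OCc1ccccc1)[C@@H](c1cc(OCc2ccccc2)c(OC)cc1Br)[C@@H](COCc1ccccc1)C1(C[Si](C)(C)C)CO1 | intermediate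
20 | (3R,4S)-3-[(benzyloxy)methyl]-4-ArA-4-ArD-2-methylidenebutan-1-ol | COc1cc(cc(Cl)c1OCc1ccccc1)[C@@H](c1cc(OCc2ccccc2)c(OC)cc1Br)[C@@H](COCc1ccccc1)C(=C)CO | intermediate
21 | {(2S)-2-[(2S,3S)-1-(benzyloxy)-3-ArA-3-ArD-propan-2-yl]oxiran-2-yl}methanol | COc1cc(cc(Cl)c1OCc1ccccc1)[C@@H](c1cc(OCc2ccccc2)c(OC)cc1Br)[C@@H](COCc1ccccc1)[C@]1(CO)CO1 | intermediate
22 | (2R)-2-[(benzyloxy)methyl]-2-[(2S,3S)-1-(benzyloxy)-3-ArA-3-ArD-propan-2-yl]oxirane | COc1cc(cc(Cl)c1OCc1ccccc1)[C@@H](c1cc(OCc2ccccc2)c(OC)cc1Br)[C@@H](COCc1ccccc1)[C@]1(COCc2ccccc2)CO1 | intermediate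
23 | aryllithium of 22 (lithium in place of the ring-A bromine) | COc1cc(cc(Cl)c1OCc1ccccc1)[C@@H](c1cc(OCc2ccccc2)c(OC)cc1[Li])[C@@H](COCc1ccccc1)[C@]1(COCc2ccccc2)CO1 | intermediate
24 | (1S,2S,3S)-7-(benzyloxy)-2,3-bis[(benzyloxy)methyl]-1-ArD-6-methoxy-1,2,3,4-tetrahydronaphthalen-3-ol (plan numbering) | COc1cc(cc(Cl)c1OCc1ccccc1)[C@H]1c2cc(OCc3ccccc3)c(OC)cc2C[C@@](O)(COCc2ccccc2)[C@@H]1COCc1ccccc1 | intermediate
25 | 1-(benzyloxy)-4-bromo-2-methoxybenzene | COc1cc(Br)ccc1OCc1ccccc1 | intermediate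
26 | 3-(benzyloxy)propanoic acid | OC(=O)CCOCc1ccccc1 | starting material
27 | 3-(benzyloxy)propanoic pivalic anhydride | CC(C)(C)C(=O)OC(=O)CCOCc1ccccc1 | intermediate
28 | (R)-4-benzyl-3-[3-(benzyloxy)propanoyl]-1,3-oxazolidin-2-one | O=C(CCOCc1ccccc1)N1[C@H](Cc2ccccc2)COC1=O | intermediate
29 | 3-bromo-4-hydroxy-5-methoxybenzaldehyde | COc1cc(C=O)cc(Br)c1O | starting material
30 | 4-(benzyloxy)-3-bromo-5-methoxybenzaldehyde | COc1cc(C=O)cc(Br)c1OCc1ccccc1 | intermediate
31 | dibutylboron (Z)-enolate of 28 | CCCCB(CCCC)O/C(=C\COCc1ccccc1)N1[C@H](Cc2ccccc2)COC1=O | intermediate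
32 | (R)-4-benzyl-3-[(2R,3R)-2-[(benzyloxy)methyl]-3-ArC-3-hydroxypropanoyl]-1,3-oxazolidin-2-one | O=C1OC[C@@H](Cc2ccccc2)N1C(=O)[C@H](COCc1ccccc1)[C@@H](O)c1cc(OC)c(OCc2ccccc2)c(Br)c1 | intermediate
33 | (R)-4-benzyl-3-[(2R,3R)-2-[(benzyloxy)methyl]-3-ArC-3-[(tert-butyldimethylsilyl)oxy]propanoyl]-1,3-oxazolidin-2-one | O=C1OC[C@@H](Cc2ccccc2)N1C(=O)[C@H](COCc1ccccc1)[C@@H](O[Si](C)(C)C(C)(C)C)c1cc(OC)c(OCc2ccccc2)c(Br)c1 | intermediate
34 | (2R,3R)-2-[(benzyloxy)methyl]-3-ArC-3-[(tert-butyldimethylsilyl)oxy]propaneperoxoic acid | OOC(=O)[C@H](COCc1ccccc1)[C@@H](O[Si](C)(C)C(C)(C)C)c1cc(OC)c(OCc2ccccc2)c(Br)c1 | intermediate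
35 | (2R,3R)-2-[(benzyloxy)methyl]-3-ArC-3-[(tert-butyldimethylsilyl)oxy]propanoic acid | OC(=O)[C@H](COCc1ccccc1)[C@@H](O[Si](C)(C)C(C)(C)C)c1cc(OC)c(OCc2ccccc2)c(Br)c1 | intermediate
36 | methyl (2R,3R)-2-[(benzyloxy)methyl]-3-ArC-3-[(tert-butyldimethylsilyl)oxy]propanoate | COC(=O)[C@H](COCc1ccccc1)[C@@H](O[Si](C)(C)C(C)(C)C)c1cc(OC)c(OCc2ccccc2)c(Br)c1 | intermediate
37 | (3R,4R)-4-ArC-3-[(benzyloxy)methyl]-4-[(tert-butyldimethylsilyl)oxy]-1-(trimethylsilyl)-2-[(trimethylsilyl)methyl]butan-2-ol | C[Si](C)(C)CC(O)(C[Si](C)(C)C)[C@H](COCc1ccccc1)[C@@H](O[Si](C)(C)C(C)(C)C)c1cc(OC)c(OCc2ccccc2)c(Br)c1 | intermediate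
38 | [(3R,4R)-4-ArC-3-[(benzyloxy)methyl]-4-[(tert-butyldimethylsilyl)oxy]-2-methylidenebutyl]trimethylsilane | C=C(C[Si](C)(C)C)[C@H](COCc1ccccc1)[C@@H](O[Si](C)(C)C(C)(C)C)c1cc(OC)c(OCc2ccccc2)c(Br)c1 | intermediate
39 | tert-butyl[(1R,2R)-1-ArC-3-(benzyloxy)-2-{2-[(trimethylsilyl)methyl]oxiran-2-yl}propoxy]dimethylsilane, both epimers at the oxirane carbon | C[Si](C)(C)CC1(CO1)[C@H](COCc1ccccc1)[C@@H](O[Si](C)(C)C(C)(C)C)c1cc(OC)c(OCc2ccccc2)c(Br)c1 | intermediate
40 | (1R,2R)-1-ArC-2-[(benzyloxy)methyl]-3-methylidenebutane-1,4-diol | C=C(CO)[C@H](COCc1ccccc1)[C@@H](O)c1cc(OC)c(OCc2ccccc2)c(Br)c1 | intermediate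
41 | (3R,4R)-4-ArC-3-[(benzyloxy)methyl]-4-hydroxy-2-methylidenebutyl 4-methylbenzenesulfonate | C=C(COS(=O)(=O)c1ccc(C)cc1)[C@H](COCc1ccccc1)[C@@H](O)c1cc(OC)c(OCc2ccccc2)c(Br)c1 | intermediate
42 | (2R,3R)-2-ArC-3-[(benzyloxy)methyl]-4-methylideneoxolane | C=C1CO[C@@H](c2cc(OC)c(OCc3ccccc3)c(Br)c2)[C@H]1COCc1ccccc1 | intermediate
43 | (3R,6R,7R)-6-ArC-7-[(benzyloxy)methyl]-1,5-dioxaspiro[2.4]heptane | C1O[C@@]12CO[C@@H](c3cc(OC)c(OCc4ccccc4)c(Br)c3)[C@H]2COCc1ccccc1 | intermediate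
44 | [4-(benzyloxy)-3-methoxyphenyl]magnesium bromide | COc1cc([Mg]Br)ccc1OCc1ccccc1 | intermediate
45 | (2R,3R,4S)-2-ArC-3-[(benzyloxy)methyl]-4-(ArE-methyl)oxolan-4-ol (plan numbering) | COc1cc(C[C@@]2(O)CO[C@@H](c3cc(OC)c(OCc4ccccc4)c(Br)c3)[C@H]2COCc2ccccc2)ccc1OCc1ccccc1 | intermediate
46 | (2R,3R,4S)-2-[4-(benzyloxy)-3-methoxy-5-(4,4,5,5-tetramethyl-1,3,2-dioxaborolan-2-yl)phenyl]-3-[(benzyloxy)methyl]-4-(ArE-methyl)oxolan-4-ol (plan numbering) | COc1cc(C[C@@]2(O)CO[C@@H](c3cc(OC)c(OCc4ccccc4)c(c3)B3OC(C)(C)C(C)(C)O3)[C@H]2COCc2ccccc2)ccc1OCc1ccccc1 | intermediate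
47 | hepta-O-benzyl ether of the target (four phenols and three primary alcohols benzylated, tertiary alcohols free) | COc1cc(C[C@@]2(O)CO[C@@H](c3cc(OC)c(OCc4ccccc4)c(-c4cc([C@H]5c6cc(OCc7ccccc7)c(OC)cc6C[C@@](O)(COCc6ccccc6)[C@@H]5COCc5ccccc5)cc(OC)c4OCc4ccccc4)c3)[C@H]2COCc2ccccc2)ccc1OCc1ccccc1 | intermediate
48 | (2S,3S,4S)-4-{4-hydroxy-3-[2-hydroxy-5-[(2R,3R,4S)-4-hydroxy-4-(4-hydroxy-3-methoxybenzyl)-3-(hydroxymethyl)oxolan-2-yl]-3-methoxyphenyl]-5-methoxyphenyl}-2,3-bis(hydroxymethyl)-7-methoxy-1,2,3,4-tetrahydronaphthalene-2,6-diol | COc1cc(C[C@@]2(O)CO[C@@H](c3cc(OC)c(O)c(-c4cc([C@H]5c6cc(O)c(OC)cc6C[C@@](O)(CO)[C@@H]5CO)cc(OC)c4O)c3)[C@H]2CO)ccc1O | target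

**Totals**
Total step count: 29.
Longest linear sequence: 14 steps (steps 3–14, then 28 and 29).

**Steps most likely to fail**

Step 14. What may go wrong: the 6-endo opening may be slower than proton transfer to the aryllithium on warming, so that bromine is lost without ring closure. Fallback: from 22 directly to 24 by a nickel-catalysed reductive cross-electrophile cyclization (NiCl2(dme), 4,4′-di-tert-butyl-2,2′-bipyridine, NaI, Et3N·HCl, Zn dust, DMPU, rt), a coupling type known for joining aryl bromides to epoxides at the less hindered carbon. Iodide opens the oxirane at CH2 to an iodohydrin, whose primary radical is captured by the arylnickel species formed at the C–Br bond; the C3–O bond again stays intact. No organolithium is involved and no further compound is isolated (F0).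

Step 10. What may go wrong: enolisation of the hindered β-benzyloxy ester may compete with the second addition, leading to β-elimination of benzyl alcohol or a stalled mono-adduct. Fallback: from acid 15, amide coupling (EDC·HCl, HOBt, MeNH(OMe)·HCl, N-methylmorpholine, CH2Cl2) should give the N-methoxy-N-methylamide, (2S,3S)-2-[(benzyloxy)methyl]-3-ArA-3-ArD-N-methoxy-N-methylpropanamide F1. A single addition of TMSCH2MgCl (THF, 0 °C) stops at the ketone, (3S,4S)-3-[(benzyloxy)methyl]-4-ArA-4-ArD-1-(trimethylsilyl)butan-2-one F2. Non-basic Takai–Lombardo methylenation (Zn, CH2Br2, TiCl4, THF/CH2Cl2) then returns to allylsilane 18.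

Step 7. What may go wrong: alkylation of an enolate shielded by two aryl groups may be slow, so that Lewis-acid cleavage of aryl benzyl ethers overtakes C–C bond formation. Fallback: from 11, the same titanium enolate is trapped with the smaller formaldehyde equivalent (1,3,5-trioxane, TiCl4, CH2Cl2, 0 °C; aldol-type hydroxymethylation under the same auxiliary control). This should give the primary alcohol, (R)-4-benzyl-3-[(2S,3S)-3-ArA-3-ArD-2-(hydroxymethyl)propanoyl]-1,3-oxazolidin-2-one F3. O-Benzylation under neutral conditions (BnBr, Ag2O, CH2Cl2) rejoins the route at 13.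

**Further compounds**
F0 | step 14 | none | none
F1 | step 10 | (2S,3S)-2-[(benzyloxy)methyl]-3-ArA-3-ArD-N-methoxy-N-methylpropanamide | COc1cc(cc(Cl)c1OCc1ccccc1)[C@@H](c1cc(OCc2ccccc2)c(OC)cc1Br)[C@@H](COCc1ccccc1)C(=O)N(C)OC
F2 | step 10 | (3S,4S)-3-[(benzyloxy)methyl]-4-ArA-4-ArD-1-(trimethylsilyl)butan-2-one | COc1cc(cc(Cl)c1OCc1ccccc1)[C@@H](c1cc(OCc2ccccc2)c(OC)cc1Br)[C@@H](COCc1ccccc1)C(=O)C[Si](C)(C)C
F3 | step 7 | (R)-4-benzyl-3-[(2S,3S)-3-ArA-3-ArD-2-(hydroxymethyl)propanoyl]-1,3-oxazolidin-2-one | COc1cc(cc(Cl)c1OCc1ccccc1)[C@@H](c1cc(OCc2ccccc2)c(OC)cc1Br)[C@@H](CO)C(=O)N1[C@H](Cc2ccccc2)COC1=O
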